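**Retrosynthetic overview**
- The strategy rests on the α-methylene-γ-lactone of the guaiane half (ring C7–C8–O–C12–C11 with exocyclic C13). Its carbonyl carbon C12 is left out until the last step and enters as CO on a C8-hydroxy C11-vinyl iodide.
- The spiro-norbornene (ring C1–C2–C3–C4–C5 bridged by C13'–C11') is cut by a Diels–Alder disconnection into a 2-acetoxyguaia-1(5),3-diene that already carries the vinyl iodide, and eudesmanolide 21. With C12 absent, 21 is the only Michael acceptor present.
- Eudesmanolide 21: (S)-Wieland–Miescher ketone supplies rings A and B. The C4' methyl comes from an epoxide opening, the C7'–C11' bond from a Negishi coupling, then the cis-lactone ring is closed and methylenated.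
- Guaiane half: the seven-membered ring comes from cyclohepta-1,3-diene, with C8 set by desymmetrisation and C7 and C10 by conjugate additions. The five-membered ring is closed by aldol condensation, C2–O is added by α'-acetoxylation, and the vinylsilane becomes the vinyl iodide.
- Ring order: decalin, eudesmane lactone, cycloheptane, cyclopentene, norbornene, and last the guaiane lactone.

Key step: step 28

Numbering: atom numbers are those of the target, C1–C15 for the guaiane half and C1'–C15' for the eudesmane half.
Assumption: the sense of induction of the cinchona catalyst (step 15) and of the phosphoramidite ligand (step 19) is taken from the parent ring systems. Each is available as its (pseudo)enantiomer.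

**Route**

Step 1
Reactants: 1 (S)-Wieland–Miescher ketone
Product: 2 (4aS,5S)-5-hydroxy-4a-methyl-4,4a,5,6,7,8-hexahydronaphthalen-2(3H)-one (C1' hydroxyl cis to the C14' methyl)
Conditions: NaBH4 (0.3 equiv), EtOH, 0 °C
Reagents that add atoms: none
Why: In this chemoselective borohydride reduction the isolated C1' ketone is more electrophilic than the enone, and hydride should come from the face opposite the angular methyl, which sets C1'.

Step 2
Reactants: 2 hydroxy enone
Product: 3 C1' tert-butyldimethylsilyl (TBS) ether of 2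
Conditions: TBSCl, imidazole, DMF, 23 °C
Reagents that add atoms: TBSCl, CC(C)(C)[Si](C)(C)Cl
Why: This is a standard silylation, and the hindered secondary silyl ether should survive the bases, organometallics and oxidants that follow and fall to fluoride at the end.

Step 3
Reactants: 3 silyl ether enone
Product: 4 C7' ethylene ketal with the double bond moved to C4'=C5'
Conditions: HOCH2CH2OH, p-TsOH (cat.), benzene, reflux, water separator
Reagents that add atoms: ethylene glycol, OCCO
Why: Acid-catalysed ketalisation of a ring-fusion enone goes through the dienol and deconjugates the alkene, as with steroidal 4-en-3-ones.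

Step 4
Reactants: 4 unsaturated ketal
Product: 5 4',5'-epoxide, oxygen on the face opposite the C14' methyl
Conditions: m-CPBA, NaHCO3, CH2Cl2, 0 °C
Reagents that add atoms: m-CPBA, OOC(=O)c1cccc(Cl)c1
Why: In this Prilezhaev epoxidation the axial angular methyl shields one face, so oxygen should be delivered to the other and set C5' and, provisionally, C4'.

Step 5
Reactants: 5 epoxide
Product: 6 5'-hydroxy-4'-methyl ketal (methyl cis to C14', tertiary hydroxyl trans)
Conditions: MeMgBr (excess), THF, 66 °C
Reagents that add atoms: MeMgBr, C[Mg]Br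
Why: The trans-diaxial (Fürst–Plattner) epoxide opening occurs at the secondary carbon C4' with inversion, which puts the methyl on the C14' face and sets C4'.

Step 6
Reactants: 6 hydroxy ketal
Product: 7 β-hydroxy ketone (C7' ketone, C5' hydroxyl)
Conditions: PPTS, acetone–H2O, 56 °C
Reagents that add atoms: water, O
Why: This mild acetal hydrolysis should leave the silyl ether and the tertiary alcohol untouched.

Step 7
Reactants: 7 β-hydroxy ketone
Product: 8 4'-methyl enone (C5'=C6', C7' ketone, methyl still cis to C14')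
Conditions: NaOH (0.1 M), MeOH, 0 °C, short contact
Reagents that add atoms: none
Why: This is an E1cB dehydration, and cold dilute base with a short contact time should avoid epimerisation of the axial C4' methyl through the extended dienolate.

Step 8
Reactants: 8 enone
Product: 10 cross-conjugated dienyl triflate (C7'–OTf, C7'=C8', C5'=C6'), via lithium dienolate 9 (not isolated)
Conditions: LiN(i-Pr)2, THF, –78 °C; PhNTf2, –78 → 0 °C
Reagents that add atoms: PhNTf2, O=S(=O)(N(c1ccccc1)S(=O)(=O)C(F)(F)F)C(F)(F)F
Why: Kinetic α'-deprotonation at C8' followed by O-triflation never touches the C4' hydrogen, so that centre is kept.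

Step 9
Reactants: 10 dienyl triflate; 11 tert-butyl (bromozincio)acetate
Product: 12 tert-butyl ester with the CH2CO2t-Bu chain (C11', C12') on C7' of the ring B diene
Conditions: Pd2(dba)3, XPhos, THF, 60 °C
Reagents that add atoms: 11 BrZnCH2CO2t-Bu, Br[Zn]CC(=O)OC(C)(C)C
Why: This Negishi coupling of an enol triflate with a zinc ester enolate forms C7'–C11' without base.

Step 10
Reactants: 12 diene ester
Product: 14 8'-alcohol (H7' and 8'-OH on the face opposite C14', C11' chain cis to C14', C5'=C6' kept), via C8' borane 13 (not isolated)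
Conditions: 9-BBN, THF, 0 → 23 °C; H2O2, NaOH, 0 °C
Reagents that add atoms: hydrogen peroxide, OO
Why: In this hydroboration–oxidation boron goes to the unsubstituted C8' of the less hindered diene double bond from the face opposite C14'. That sets C7' correctly and gives a C8' alcohol that steps 11 and 12 invert.

Step 11
Reactants: 14 alcohol
Product: 15 β,γ-unsaturated C8' ketone
Conditions: Dess–Martin periodinane, NaHCO3, CH2Cl2, 0 °C
Reagents that add atoms: none
Why: The buffered Dess–Martin oxidation is neutral enough to leave C7' and the C5'=C6' double bond in place.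

Step 12
Reactants: 15 ketone
Product: 17 cis-fused γ-lactone (C8'–O and C7'–C11' both cis to C14'), via lithium alkoxide 16 (not isolated)
Conditions: LiBH(s-Bu)3, THF, –78 °C, then 23 °C
Reagents that add atoms: none
Why: The bulky hydride should attack opposite the syn-axial C14' methyl and give the axial alkoxide, which sets C8'. This alkoxide lies cis to the ester chain and closes the lactone by acyl substitution.

Step 13
Reactants: 17 lactone
Product: 21 C1'-OTBS eudesma-5',11'(13')-dien-12',8'-olide, via lithium enolate 18 (not isolated), via Mannich base 19 (not isolated), via methiodide 20 (not isolated)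
Conditions: LiN(i-Pr)2, THF, –78 °C; CH2=NMe2+ I–; MeI; DBU, CH2Cl2, 23 °C
Reagents that add atoms: Eschenmoser's salt, C=[N+](C)C.[I-]
Why: This is the standard α-methylenation of a lactone by Mannich aminomethylation, quaternisation and Hofmann-type elimination.

Step 14
Reactants: 22 cyclohepta-1,3-diene
Product: 23 6,7-dioxabicyclo[3.2.2]non-8-ene (meso endoperoxide)
Conditions: O2, tetraphenylporphyrin, hν, CH2Cl2, –20 °C
Reagents that add atoms: oxygen, O=O
Why: The [4+2] cycloaddition of singlet oxygen to a cyclic 1,3-diene gives the meso cis-bridged peroxide.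

Step 15
Reactants: 23 endoperoxide
Product: 24 (R)-4-hydroxycyclohept-2-enone (carbinol carbon = C8, carbonyl = C5)
Conditions: 9-O-acetylcupreine (10 mol %), CH2Cl2, 23 °C
Reagents that add atoms: none
Why: In this catalytic asymmetric Kornblum–DeLaMare rearrangement the chiral base removes one of the two enantiotopic bridgehead hydrogens, which sets C8.

Step 16
Reactants: 24 hydroxy enone
Product: 25 (R)-4-(TBSO)cyclohept-2-enone
Conditions: TBSCl, imidazole, DMF, 0 °C
Reagents that add atoms: TBSCl, CC(C)(C)[Si](C)(C)Cl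
Why: Silylation blocks β-elimination and provides the bulky γ-substituent that steers the next step.

Step 17
Reactants: 25 silyloxy enone; 26 (1-bromovinyl)trimethylsilane
Product: 28 trans-3-[1-(trimethylsilyl)vinyl]-4-(TBSO)cycloheptanone (C7 chain trans to C8–O), via Grignard reagent 27 (not isolated)
Conditions: 26, Mg, THF; CuBr·SMe2 (20 mol %), 25, –78 → –40 °C
Reagents that add atoms: 26 (1-bromovinyl)trimethylsilane, C=C(Br)[Si](C)(C)C
Why: The copper-catalysed conjugate addition occurs anti to the γ-silyloxy group and sets C7, and the 1-silylvinyl group is a robust mask for the vinyl iodide.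

Step 18
Reactants: 28 ketone
Product: 30 5-(TBSO)-6-[1-(trimethylsilyl)vinyl]cyclohept-2-enone (C5 ketone, C1=C10), via silyl enol ether 29 (not isolated)
Conditions: LiN(i-Pr)2, Me3SiCl, THF, –78 °C; Pd(OAc)2, MeCN, 23 °C
Reagents that add atoms: none
Why: Kinetic enolsilylation takes place on the C1 side, away from the branched C7, and Saegusa–Ito dehydrogenation then gives the enone.

Step 19
Reactants: 30 enone
Product: 32 C5 trimethylsilyl enol ether (C5=C1) with the C10 methyl trans to C8–O and cis to the C7 chain, via zinc enolate 31 (not isolated)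
Conditions: Me2Zn, Cu(OTf)2 (2 mol %), (R,S,S)-BINOL bis(1-phenylethyl)amine phosphoramidite (4 mol %), toluene, –30 °C; Me3SiOTf
Reagents that add atoms: dimethylzinc, C[Zn]C; trimethylsilyl triflate, C[Si](C)(C)OS(=O)(=O)C(F)(F)F
Why: In this copper-catalysed asymmetric conjugate addition the ligand rather than the remote ring substituents should fix C10, and silylation stores the regiodefined enolate.

Step 20
Reactants: 32 silyl enol ether; 33 1-bromobut-2-yne
Product: 35 2-(but-2-ynyl)-3-methylcycloheptanone (C1 chain trans to the C10 methyl), via lithium enolate 34 (not isolated)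
Conditions: MeLi, THF, 0 °C; 33, DMPU, –78 → –20 °C
Reagents that add atoms: 33 1-bromobut-2-yne, CC#CCBr
Why: The lithium enolate is released regiospecifically from the silyl enol ether and should be alkylated anti to the neighbouring methyl, which sets C1 in its more stable trans arrangement.

Step 21
Reactants: 35 alkynyl ketone
Product: 36 1,4-diketone (C5 and C3 carbonyls)
Conditions: Ph3PAuNTf2 (2 mol %), dioxane–H2O, 60 °C
Reagents that add atoms: water, O
Why: In this carbonyl-assisted alkyne hydration, 5-exo attack of the C5 carbonyl oxygen on the activated alkyne places the new carbonyl on C3.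

Step 22
Reactants: 36 diketone
Product: 37 guai-4-en-3-one (C3 ketone, C4(Me)=C5, H1 cis to the C10 methyl)
Conditions: KOH, EtOH, 60 °C
Reagents that add atoms: none
Why: The intramolecular aldol condensation of the 1,4-diketone closes the five-membered ring (C4 onto C5), while the alternative aldol would need a bridgehead enone and is reversible.

Step 23
Reactants: 37 enone
Product: 38 2-acetoxyguai-4-en-3-one (acetoxy cis to H1 and to the C10 methyl)
Conditions: Mn(OAc)3·2H2O, benzene, reflux, water separator
Reagents that add atoms: manganese triacetate, [Mn+3].CC(=O)[O-].CC(=O)[O-].CC(=O)[O-]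
Why: Mn(OAc)3 α'-acetoxylation of the enone delivers acetate to the convex face of the hydroazulenone (the face of H1, away from C10), which sets C2 in its more stable arrangement.

Step 24
Reactants: 38 vinylsilane
Product: 39 C11 vinyl iodide
Conditions: N-iodosuccinimide, MeCN, 0 → 23 °C, dark
Reagents that add atoms: N-iodosuccinimide, O=C1CCC(=O)N1I
Why: Iododesilylation is an ipso substitution driven by the β-silicon effect, and the only other alkene is the deactivated enone double bond.

Step 25
Reactants: 39 enone
Product: 40 3-hydroxy-2-acetoxyguai-4-ene (hydroxyl cis to the acetate)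
Conditions: NaBH4, CeCl3·7H2O, MeOH, –78 °C
Reagents that add atoms: none
Why: This Luche 1,2-reduction delivers hydride anti to the C2 acetate, and the C3 centre is lost again in step 26.

Step 26
Reactants: 40 allylic alcohol; 21 eudesmanolide
Product: 42 bis-TBS spiro-norbornene adduct (C8-OTBS, C1'-OTBS, C2-OAc, C11 vinyl iodide), via diene 41 (not isolated)
Conditions: 21 (2 equiv), Ph2S[OC(CF3)2Ph]2 (Martin sulfurane), CH2Cl2, –40 → 0 °C; then 13 kbar, 20 °C
Reagents that add atoms: none
Why: Sulfurane dehydration (loss of the C3 oxygen and H1) should release the 5-acetoxycyclopentadiene cold, and pressure should drive its Diels–Alder reaction ahead of 1,5-hydrogen shifts, with four features setting C1, C3 and C11': CH2-13' bonds to the substituted terminus C1 and C11' to the free terminus C3 so that no vicinal quaternary carbons form, the 1,1-disubstituted dienophile must place C7' exo under C2 and therefore attacks the diene face opposite both the C2 acetate and the C14 methyl, and the lactone reacts on its convex H7'/H8' face with C12' endo.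

Step 27
Reactants: 42 bis-silyl ether
Product: 43 C8-hydroxy C11-vinyl iodide with free C1' hydroxyl (precursor of the key step)
Conditions: HF·pyridine, THF–pyridine, 0 → 23 °C
Reagents that add atoms: none
Why: Fluoride-mediated desilylation under buffered acidic conditions spares the acetate, the lactone and the vinyl iodide.

Step 28
Reactants: 43 hydroxy vinyl iodide; 44 carbon monoxide
Product: 45 target
Conditions: Pd(PPh3)4 (10 mol %), CO (1 atm), i-Pr2NEt, THF–MeCN, 55 °C, 5 mM
Reagents that add atoms: 44 carbon monoxide, [C-]#[O+]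
Why: Zerovalent palladium from Pd(PPh3)4 adds oxidatively to the C11–I bond, CO inserts into the vinyl–palladium bond to give a divalent acylpalladium iodide, and the C8 hydroxyl attacks this acyl group while i-Pr2NEt takes up HI and zerovalent palladium is released. The closest known reaction type is the palladium-catalysed carbonylative lactonisation of 3-halo-homoallylic alcohols to α-methylene-γ-butyrolactones. The one ring that closes (C7–C8–O–C12–C11) does so by 5-exo-trig acyl substitution at C12, and the bonds formed are C11–C12 and C12–O. No stereocentre is created, because the trans ring fusion is fixed by C8 and C7 from steps 15 and 17. Only chemoselectivity is needed and the substrate provides it: the C–I bond is the single site for oxidative addition (neither the C2 acetate nor the C8'–O bond is allylic), and the C8 hydroxyl lies three atoms from the acyl carbon whereas the neopentyl C1' hydroxyl could react only intermolecularly, which dilution suppresses. Because this Michael acceptor appears only here, it never meets an enolate, a hydride or the diene.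

**Compound list**
1 | (S)-Wieland–Miescher ketone | C[C@]12CCC(=O)C=C1CCCC2=O | starting material
2 | C1' alcohol (OH cis to C14') | C[C@]12CCC(=O)C=C1CCC[C@@H]2O | intermediate
3 | C1' TBS ether enone | C[C@]12CCC(=O)C=C1CCC[C@@H]2O[Si](C)(C)C(C)(C)C | intermediate
4 | C7' ketal, C4'=C5' | C[C@]12CCC3(OCCO3)CC1=CCC[C@@H]2O[Si](C)(C)C(C)(C)C | intermediate
5 | 4',5'-epoxide (O trans to C14') | C[C@]12CCC3(OCCO3)C[C@@]14O[C@H]4CC[C@@H]2O[Si](C)(C)C(C)(C)C | intermediate
6 | 5'-hydroxy-4'-methyl ketal | C[C@]12CCC3(OCCO3)C[C@]1(O)[C@H](C)CC[C@@H]2O[Si](C)(C)C(C)(C)C | intermediate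
7 | 5'-hydroxy-7'-ketone | C[C@]12CCC(=O)C[C@]1(O)[C@H](C)CC[C@@H]2O[Si](C)(C)C(C)(C)C | intermediate
8 | 4'-methyl enone | C[C@]12CCC(=O)C=C1[C@H](C)CC[C@@H]2O[Si](C)(C)C(C)(C)C | intermediate
9 | lithium dienolate of 8 | [Li+].C[C@]12CC=C([O-])C=C1[C@H](C)CC[C@@H]2O[Si](C)(C)C(C)(C)C | intermediate
10 | dienyl triflate | C[C@]12CC=C(OS(=O)(=O)C(F)(F)F)C=C1[C@H](C)CC[C@@H]2O[Si](C)(C)C(C)(C)C | intermediate
11 | tert-butyl (bromozincio)acetate | Br[Zn]CC(=O)OC(C)(C)C | starting material
12 | diene tert-butyl ester | C[C@]12CC=C(CC(=O)OC(C)(C)C)C=C1[C@H](C)CC[C@@H]2O[Si](C)(C)C(C)(C)C | intermediate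
13 | C8' 9-borabicyclononyl borane | C[C@]12C[C@@H](B3C4CCCC3CCC4)[C@H](CC(=O)OC(C)(C)C)C=C1[C@H](C)CC[C@@H]2O[Si](C)(C)C(C)(C)C | intermediate
14 | 8'-alcohol (OH trans to C14') | C[C@]12C[C@@H](O)[C@H](CC(=O)OC(C)(C)C)C=C1[C@H](C)CC[C@@H]2O[Si](C)(C)C(C)(C)C | intermediate
15 | C8' ketone | C[C@]12CC(=O)[C@H](CC(=O)OC(C)(C)C)C=C1[C@H](C)CC[C@@H]2O[Si](C)(C)C(C)(C)C | intermediate
16 | lithium 8'-alkoxide (O cis to C14') | [Li+].C[C@]12C[C@H]([O-])[C@H](CC(=O)OC(C)(C)C)C=C1[C@H](C)CC[C@@H]2O[Si](C)(C)C(C)(C)C | intermediate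
17 | cis-fused lactone | O=C1O[C@H]2C[C@@]3(C)C(=C[C@H]2C1)[C@H](C)CC[C@@H]3O[Si](C)(C)C(C)(C)C | intermediate
18 | lithium enolate of 17 | [Li+].[O-]C=1O[C@H]2C[C@@]3(C)C(=C[C@H]2C=1)[C@H](C)CC[C@@H]3O[Si](C)(C)C(C)(C)C | intermediate
19 | 11'-(dimethylaminomethyl) lactone | CN(C)C[C@@H]1C(=O)O[C@H]2C[C@@]3(C)C(=C[C@H]21)[C@H](C)CC[C@@H]3O[Si](C)(C)C(C)(C)C | intermediate
20 | methiodide of 19 | [I-].C[N+](C)(C)C[C@@H]1C(=O)O[C@H]2C[C@@]3(C)C(=C[C@H]21)[C@H](C)CC[C@@H]3O[Si](C)(C)C(C)(C)C | intermediate
21 | C1'-OTBS α-methylene eudesmanolide | C=C1C(=O)O[C@H]2C[C@@]3(C)C(=C[C@H]21)[C@H](C)CC[C@@H]3O[Si](C)(C)C(C)(C)C | intermediate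
22 | cyclohepta-1,3-diene | C1=CC=CCCC1 | starting material
23 | meso endoperoxide | C1C[C@@H]2C=C[C@H](C1)OO2 | intermediate
24 | (R)-4-hydroxycyclohept-2-enone | O=C1C=C[C@H](O)CCC1 | intermediate
25 | (R)-4-(TBSO)cyclohept-2-enone | O=C1C=C[C@H](O[Si](C)(C)C(C)(C)C)CCC1 | intermediate
26 | (1-bromovinyl)trimethylsilane | C=C(Br)[Si](C)(C)C | starting material
27 | [1-(trimethylsilyl)vinyl]magnesium bromide | C=C([Mg]Br)[Si](C)(C)C | intermediate
28 | trans-3-(1-silylvinyl)-4-(TBSO)cycloheptanone | O=C1C[C@@H](C(=C)[Si](C)(C)C)[C@H](O[Si](C)(C)C(C)(C)C)CCC1 | intermediate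
29 | C5 silyl enol ether (C5=C1) | C[Si](C)(C)OC=1C[C@@H](C(=C)[Si](C)(C)C)[C@H](O[Si](C)(C)C(C)(C)C)CCC=1 | intermediate
30 | cycloheptenone (C1=C10) | O=C1C[C@@H](C(=C)[Si](C)(C)C)[C@H](O[Si](C)(C)C(C)(C)C)CC=C1 | intermediate
31 | methylzinc enolate | C[Zn]OC=1C[C@@H](C(=C)[Si](C)(C)C)[C@H](O[Si](C)(C)C(C)(C)C)C[C@@H](C)C=1 | intermediate
32 | 10-methyl silyl enol ether | C[Si](C)(C)OC=1C[C@@H](C(=C)[Si](C)(C)C)[C@H](O[Si](C)(C)C(C)(C)C)C[C@@H](C)C=1 | intermediate
33 | 1-bromobut-2-yne | CC#CCBr | starting material
34 | lithium enolate | [Li+].[O-]C=1C[C@@H](C(=C)[Si](C)(C)C)[C@H](O[Si](C)(C)C(C)(C)C)C[C@@H](C)C=1 | intermediate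
35 | butynyl ketone | O=C1C[C@@H](C(=C)[Si](C)(C)C)[C@H](O[Si](C)(C)C(C)(C)C)C[C@@H](C)[C@@H]1CC#CC | intermediate
36 | 1,4-diketone | O=C1C[C@@H](C(=C)[Si](C)(C)C)[C@H](O[Si](C)(C)C(C)(C)C)C[C@@H](C)[C@@H]1CC(=O)CC | intermediate
37 | guai-4-en-3-one | CC1=C2C[C@@H](C(=C)[Si](C)(C)C)[C@H](O[Si](C)(C)C(C)(C)C)C[C@@H](C)[C@@H]2CC1=O | intermediate
38 | 2-acetoxy enone | CC1=C2C[C@@H](C(=C)[Si](C)(C)C)[C@H](O[Si](C)(C)C(C)(C)C)C[C@@H](C)[C@@H]2[C@@H](OC(C)=O)C1=O | intermediate
39 | vinyl iodide enone | CC1=C2C[C@@H](C(I)=C)[C@H](O[Si](C)(C)C(C)(C)C)C[C@@H](C)[C@@H]2[C@@H](OC(C)=O)C1=O | intermediate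
40 | allylic alcohol | CC1=C2C[C@@H](C(I)=C)[C@H](O[Si](C)(C)C(C)(C)C)C[C@@H](C)[C@@H]2[C@@H](OC(C)=O)[C@H]1O | intermediate
41 | 2-acetoxyguaia-1(5),3-diene | CC1=C[C@H](OC(C)=O)C2=C1C[C@@H](C(I)=C)[C@H](O[Si](C)(C)C(C)(C)C)C[C@H]2C | intermediate
42 | bis-TBS Diels–Alder adduct | CC(C)(C)[Si](C)(C)O[C@@H]2C[C@@H](C)[C@]34C[C@]5(C(=O)O[C@H]6C[C@@]7(C)C(=C[C@H]65)[C@H](C)CC[C@@H]7O[Si](C)(C)C(C)(C)C)[C@H](C(C)=C3C[C@H]2C(I)=C)[C@@H]4OC(C)=O | intermediate
43 | C8-hydroxy C11-vinyl iodide | O[C@@H]2C[C@@H](C)[C@]34C[C@]5(C(=O)O[C@H]6C[C@@]7(C)C(=C[C@H]65)[C@H](C)CC[C@@H]7O)[C@H](C(C)=C3C[C@H]2C(I)=C)[C@@H]4OC(C)=O | intermediate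
44 | carbon monoxide | [C-]#[O+] | starting material
45 | target | C=C1C(=O)O[C@@H]2C[C@@H](C)[C@]34C[C@]5(C(=O)O[C@H]6C[C@@]7(C)C(=C[C@H]65)[C@H](C)CC[C@@H]7O)[C@H](C(C)=C3C[C@@H]12)[C@@H]4OC(C)=O | target

**Step count**
- Total step count: 28.
- Longest linear sequence: 16 steps (steps 1–13, then 26–28).

**Steps most likely to fail**

1. **Step 26.** Several processes may divert the step:
   - ionisation at C3 may be intercepted by the neighbouring acetate;
   - the proton may be lost from C6 instead of C1;
   - suprafacial 1,5-hydrogen shifts may erode C2 before the slow cycloaddition;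
   - attack on the acetoxy face, the electronically preferred face of 5-oxygenated cyclopentadienes, may compete.

   The fallback sets out from 40 and 21 and releases the diene without any cation, slowly and in the presence of the dienophile. 2,4-Dinitrobenzenesulfenyl chloride and Et3N convert 40 into the C3 sulfenate ester F1. This rearranges by a suprafacial [2,3]-shift to the tertiary C5 allylic sulfoxide F2, whose sulfur lies cis to H1. Gentle warming in a concentrated solution of 21 brings about the sulfoxide syn-elimination to diene 41, which is trapped as it forms. The route is rejoined at 42.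

2. **Step 19.** Slow transfer of the methyl group from zinc, and a mismatch between ligand and ring substituents, may give poor facial selectivity at C10. The fallback sets out from 32, as whatever mixture is obtained, and sets C10 by hydride instead of methyl delivery. Pd(OAc)2 oxidation erases the centre and gives the 10-methyl enone F3. Copper hydride conjugate reduction (CuCl, NaOt-Bu, p-tol-BINAP, Ph2SiH2) then adds hydrogen to C10 under ligand control to give the diphenylsilyl enol ether F4. Treatment with Bu4N[Ph3SiF2] and 33 alkylates F4, and the route is rejoined at 35.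

3. **Step 28.** Capture of the acylpalladium species by the C8 hydroxyl may be slow. Protodeiodination, palladium hydride migration of the exocyclic double bond into the ring, or acylation of a C1' hydroxyl of a second molecule could then take over. The fallback sets out from 42 and keeps CO as the source of C12 but separates insertion from ring closure. Methoxycarbonylation (PdCl2(PPh3)2, CO, MeOH, Et3N, DMF) gives the acrylate methyl ester F5. HF·pyridine frees the dihydroxy ester F6, and a trace of p-TsOH in benzene closes the lactone by transesterification. The route is rejoined at 45.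

**Further compounds**
F1 | step 26 | C3 2,4-dinitrobenzenesulfenate of 40 | CC1=C2C[C@@H](C(I)=C)[C@H](O[Si](C)(C)C(C)(C)C)C[C@@H](C)[C@@H]2[C@@H](OC(C)=O)[C@H]1OSc1ccc(cc1[N+](=O)[O-])[N+](=O)[O-]
F2 | step 26 | C5 allylic 2,4-dinitrophenyl sulfoxide (C3=C4, sulfur cis to H1) | CC1=C[C@H](OC(C)=O)[C@H]2[C@H](C)C[C@@H](O[Si](C)(C)C(C)(C)C)[C@H](C(I)=C)C[C@@]12S(=O)c1ccc(cc1[N+](=O)[O-])[N+](=O)[O-]
F3 | step 19 | 10-methyl enone (C1=C10) | O=C1C[C@@H](C(=C)[Si](C)(C)C)[C@H](O[Si](C)(C)C(C)(C)C)CC(C)=C1
F4 | step 19 | diphenylsilyl enol ether with C10 set | c1ccccc1[SiH](c2ccccc2)OC=3C[C@@H](C(=C)[Si](C)(C)C)[C@H](O[Si](C)(C)C(C)(C)C)C[C@@H](C)C=3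
F5 | step 28 | bis-TBS acrylate methyl ester | CC(C)(C)[Si](C)(C)O[C@@H]2C[C@@H](C)[C@]34C[C@]5(C(=O)O[C@H]6C[C@@]7(C)C(=C[C@H]65)[C@H](C)CC[C@@H]7O[Si](C)(C)C(C)(C)C)[C@H](C(C)=C3C[C@H]2C(=C)C(=O)OC)[C@@H]4OC(C)=O
F6 | step 28 | dihydroxy acrylate methyl ester | O[C@@H]2C[C@@H](C)[C@]34C[C@]5(C(=O)O[C@H]6C[C@@]7(C)C(=C[C@H]65)[C@H](C)CC[C@@H]7O)[C@H](C(C)=C3C[C@H]2C(=C)C(=O)OC)[C@@H]4OC(C)=O
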